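Which flask ends with the most target, when they differ in temperature and in nothing else?

    intermediate → target (k1 = 0.0151 s⁻¹, Ea1 = 89.0 kJ mol⁻¹)
    substrate + coupling partner → intermediate + by-product (k2 = 0.0117 M⁻¹ s⁻¹, Ea2 = 63.0 kJ mol⁻¹)
    intermediate → decomposed reagent (k3 = 0.0475 s⁻¹, Ea3 = 99.0 kJ mol⁻¹)
    substrate → decomposition product (k4 = 4.77 × 10⁻⁵ s⁻¹, Ea4 = 120 kJ mol⁻¹)
    (constants at 70 °C)

| setting | teal | blue | green |
|---|---|---|---|
| substrate | 2.0 M | 2.0 M | 2.0 M |
| coupling partner | 1.80 M | 1.80 M | 1.80 M |
| temperature | 100 °C | 85 °C | 70 °C |
| time | 20 s | 20 s | 20 s |

* the best flask by amount of target, in percent of the substrate charged; "all alike" if 1.5 percentage points covers them all (teal / blue / green / all alike)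
* amount of target at the end, in percent of the substrate charged, teal
* amount of target at the end, in percent of the substrate charged, blue
* amount of target at the end, in percent of the substrate charged, green

- constants are those at 70 °C; use the activation energies for any other temperature

Target comes from intermediate, and the step to decomposed reagent drains the same intermediate, so I first asked how it divides. Both exits are first order. For green, the constant toward target over the sum of both exit constants was 24.1%; I called this the branching share S, the selectivity of the intermediate.

From green to teal the step to target speeds up by 12. Between the same two temperatures, the logarithm of such a factor scales with activation energy, so the step to decomposed reagent speeds up by 16.3. That put S for teal at 19.3%, lower than green's. The next question was how much intermediate each flask makes.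

At the start of teal, coupling used substrate 89 times as fast as decomposition did, so I dropped decomposition. Coupling partner is the limiting reagent, at 1.80 M against 2.0 M of substrate. I treated the charges as equal at their mean, so the consumed fraction of partner is x/(1+x), where x is rate constant times mean charge times time. This gave 65.2% of the substrate charged coupled in teal and 27.7% in green.

Last, does that material leave intermediate in time? The drain time τ, the inverse of the summed exit constants, was 1.04 s in teal, far shorter than 20 s, so I ignored the lag there. In green τ was 16.0 s. Treating green as a steady feed into a tank with that time constant, I reckoned that 43.0% of the coupled material had drained by the end.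

My reckoning gave teal 12.6% and green 2.87%. Blue, between them in temperature, I expected between them in target, so I chose teal.

The forecast also chose teal, with 12.9% for teal, 9.5% for blue and 3.3% for green, reasoning that “the hottest flask wins on sheer throughput”. Its teal and green figures stood above mine.

The simulation gave 13.0% in teal, 9.51% in blue and 3.31% in green, so teal was best. At 20.0 s, green still held 15.4% of the substrate charged as intermediate, against 1.05% in teal. In teal, 1.36 M of by-product meant 68.0% of the substrate charged had coupled; taking off the standing intermediate and applying S of 19.3% gave 12.9% of target. In green, the same step with S of 24.1% and 0.583 M of by-product gave 3.31%, beside the 3.31% found there.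

(Its constants are assumed, and the outcome is calculated.)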